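**Retrosynthetic overview**
- Robustol is opened at the diaryl ether C–O bond. The ring A phenol oxygen and the ring B carbon flanked by OH and the chain both come from the two identical resorcinol rings of 1,14-bis(3,5-dihydroxyphenyl)tetradecane, joined by a dehydrogenative O–H/C–H ring closure.
- The bis-resorcinol comes from its tetramethyl ether by global O-demethylation.
- The tetramethyl ether comes from two benzylic C(sp3)–C(sp3) bonds: two 3,5-dimethoxybenzyl Grignard units and 1,12-dibromododecane.
- Ring order: both benzene rings are bought; the 20-membered macrocycle is the only ring made and it closes last.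

Assumption: the target has no stereocentre and is achiral (the 20-membered ring is too large for stable planar chirality), so no enantiocontrol is needed.

**Step 1**
Reactants: 1 3,5-dimethoxybenzyl chloride; 2 1,12-dibromododecane
Product: 4 1,14-bis(3,5-dimethoxyphenyl)tetradecane, via (3,5-dimethoxybenzyl)magnesium chloride 3 (not isolated)
Conditions: 1 (2.6 equiv), Mg, 2-MeTHF, 0 °C, slow addition; then 2 (1.0 equiv), Li2CuCl4 (5 mol%), THF/NMP, –10 °C to rt
Reagents that add atoms: none
Why: Copper-catalysed sp3–sp3 Grignard cross-coupling (Kochi type) at both ends of the primary dibromide; the benzyl chloride and 2-MeTHF keep Wurtz homocoupling low, and no stereocentre is formed.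

**Step 2**
Reactants: 4 1,14-bis(3,5-dimethoxyphenyl)tetradecane
Product: 5 1,14-bis(3,5-dihydroxyphenyl)tetradecane
Conditions: BBr3 (6 equiv), CH2Cl2, –78 °C to rt; then MeOH/H2O
Reagents that add atoms: none
Why: Lewis-acid cleavage of aryl methyl ethers (BBr3 demethylation), standard for 5-alkylresorcinol dimethyl ethers; the saturated chain is inert.

**Step 3**
Reactants: 5 1,14-bis(3,5-dihydroxyphenyl)tetradecane
Product: 7 robustol, via quinol-ether dienone 6 (not isolated)
Conditions: CuCl2 (10 mol%) + iPr3TACN (11 mol%; 1,4,7-triisopropyl-1,4,7-triazacyclononane; gives CuCl2(iPr3TACN), divalent copper), 2,6-diphenylpyridine (1 equiv), O2 (0.55 equiv, gas-tight syringe pump, 8 h), degassed PhCl/THF 9:1, 1 mM, 40 °C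
Reagents that add atoms: none
Why: Proposed new method: copper-catalysed aerobic para-selective O–H/C–H macro-etherification of a bis-resorcinol — the bulky triamine–copper catalyst and O2 give a dicopper–dioxygen (Cu2O2) species that takes a hydrogen atom from one neutral resorcinol OH to leave a copper-bound phenoxyl (ring B, electrophilic at the carbons ortho and para to that oxygen), while a hydroxyl of the other ring sits on divalent copper as a nucleophilic phenoxide (ring A); the isopropyl groups screen the ortho carbons, in particular the carbon between the two oxygens, which is ortho to whichever oxygen is bound, so the phenoxide oxygen attacks the para carbon (flanked by OH and the chain) to give quinol ether 6, which enolises at once to the aromatic diaryl ether 7 and erases its transient stereocentre; because no free phenoxyl radical leaves copper, C–C coupling is disfavoured, the 20-membered ring closes in preference to oligomers at 1 mM, and the only further couplings open to 7 are intermolecular, which dilution and the metered O2 (overall 5 + 0.5 O2 → 7 + H2O) hold back; closest known reaction type: copper–amine catalysed aerobic oxidative C–O coupling of phenols as used for poly(phenylene oxide)s, including para-selective coupling of ortho-unsubstituted phenols with triazacyclononane–copper catalysts, so far not shown for resorcinols or for a single ring-closing coupling.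

**Compound list**
1 | 3,5-dimethoxybenzyl chloride | COc1cc(CCl)cc(OC)c1 | starting material
2 | 1,12-dibromododecane | BrCCCCCCCCCCCCBr | starting material
3 | (3,5-dimethoxybenzyl)magnesium chloride | COc1cc(C[Mg]Cl)cc(OC)c1 | intermediate (not isolated)
4 | 1,14-bis(3,5-dimethoxyphenyl)tetradecane | COc1cc(CCCCCCCCCCCCCCc2cc(OC)cc(OC)c2)cc(OC)c1 | intermediate
5 | 1,14-bis(3,5-dihydroxyphenyl)tetradecane | Oc1cc(O)cc(CCCCCCCCCCCCCCc2cc(O)cc(O)c2)c1 | intermediate
6 | quinol-ether dienone: macrocyclic 4-aryloxy-3-hydroxy-5-alkylcyclohexa-2,5-dien-1-one tautomer of 7, the sp3 ring carbon carrying H and the ring A oxygen (racemic, transient) | Oc1cc2cc(c1)OC1C(O)=CC(=O)C=C1CCCCCCCCCCCCCC2 | intermediate (not isolated)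
7 | robustol: 20-membered macrocycle in which a 3-hydroxyphenyl ring A and a 2,4-dihydroxyphenyl ring B are joined by an ether oxygen (meta to OH and chain on ring A; on ring B at the carbon between an OH and the chain) and by a (CH2)14 chain; achiral | Oc1cc2cc(c1)Oc1c(O)cc(O)cc1CCCCCCCCCCCCCC2 | target

**Total step count:** 3. **Longest linear sequence:** 3 steps (1/2 → 4 → 5 → 7).

**Steps most likely to fail, with fallbacks**

Step 3 (new macro-etherification; risks are C–C coupling, attack at the carbon between the two oxygens, oligomers and further oxidation). The fallback sets out from 4 and comes back at 7, using only known reactions. NaSEt (1.1 equiv, DMF, 140 °C) cleaves one methyl ether statistically, with unreacted 4 recycled, to give 3-[14-(3,5-dimethoxyphenyl)tetradecyl]-5-methoxyphenol F6. Ac2O/pyridine gives 3-[14-(3,5-dimethoxyphenyl)tetradecyl]-5-methoxyphenyl acetate F7, in which ring A is deactivated. NIS (1.0 equiv, cat. CF3CO2H, MeCN, 0 °C) then iodinates only the dimethoxy ring, at the carbon between the chain and a methoxy group, to give 3-[14-(2-iodo-3,5-dimethoxyphenyl)tetradecyl]-5-methoxyphenyl acetate F8. K2CO3/MeOH frees the phenol 3-[14-(2-iodo-3,5-dimethoxyphenyl)tetradecyl]-5-methoxyphenol F9. Intramolecular Ullmann diaryl ether coupling (CuI, picolinic acid, K3PO4, DMSO, 90 °C, syringe-pump addition to 2 mM) closes the same C–O bond to give robustol tri-O-methyl ether F10. BBr3 (CH2Cl2, –78 °C to rt) then gives 7.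

Step 1 (risks are Wurtz homocoupling of the benzyl Grignard and incomplete second coupling). The fallback sets out from 1 and comes back at 4, replacing the Grignard cross-coupling by stabilised-carbanion alkylation. PhSO2Na (DMF, 80 °C) converts 1 into 3,5-dimethoxybenzyl phenyl sulfone F1. Its lithium carbanion (n-BuLi, THF, –78 °C, 2.2 equiv) alkylates 2 at both ends to give 1,14-bis(3,5-dimethoxyphenyl)-1,14-bis(phenylsulfonyl)tetradecane F2 (stereoisomer mixture, irrelevant). Mg in MeOH (50 °C) removes both sulfonyl groups to give 4.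

Step 2 (least risky; possible incomplete cleavage of four ethers). The fallback sets out from 2 and comes back at 5 with no methyl ether in the route. PPh3 (2.2 equiv, MeCN, reflux) gives dodecane-1,12-diylbis(triphenylphosphonium) dibromide F3. Double deprotonation with KN(SiMe3)2 (THF, –78 °C) and Wittig reaction with bought 3,5-bis(benzyloxy)benzaldehyde F4 (2.1 equiv) gives 1,14-bis[3,5-bis(benzyloxy)phenyl]tetradeca-1,13-diene F5 (Z/E mixture). H2 over Pd/C (EtOAc/EtOH, rt) saturates both alkenes and cleaves the four benzyl ethers in one operation to give 5.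

**Further compounds**
F1 | step 1 | 3,5-dimethoxybenzyl phenyl sulfone | COc1cc(CS(=O)(=O)c2ccccc2)cc(OC)c1
F2 | step 1 | 1,14-bis(3,5-dimethoxyphenyl)-1,14-bis(phenylsulfonyl)tetradecane (meso/racemic mixture) | COc1cc(C(CCCCCCCCCCCCC(c2cc(OC)cc(OC)c2)S(=O)(=O)c2ccccc2)S(=O)(=O)c2ccccc2)cc(OC)c1
F3 | step 2 | dodecane-1,12-diylbis(triphenylphosphonium) dibromide | [Br-].[Br-].c1ccc(cc1)[P+](c1ccccc1)(c1ccccc1)CCCCCCCCCCCC[P+](c1ccccc1)(c1ccccc1)c1ccccc1
F4 | step 2 | 3,5-bis(benzyloxy)benzaldehyde (bought) | O=Cc1cc(OCc2ccccc2)cc(OCc2ccccc2)c1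
F5 | step 2 | 1,14-bis[3,5-bis(benzyloxy)phenyl]tetradeca-1,13-diene (Z/E mixture) | C(=CCCCCCCCCCCC=Cc1cc(OCc2ccccc2)cc(OCc2ccccc2)c1)c1cc(OCc2ccccc2)cc(OCc2ccccc2)c1
F6 | step 3 | 3-[14-(3,5-dimethoxyphenyl)tetradecyl]-5-methoxyphenol | COc1cc(O)cc(CCCCCCCCCCCCCCc2cc(OC)cc(OC)c2)c1
F7 | step 3 | 3-[14-(3,5-dimethoxyphenyl)tetradecyl]-5-methoxyphenyl acetate | COc1cc(OC(C)=O)cc(CCCCCCCCCCCCCCc2cc(OC)cc(OC)c2)c1
F8 | step 3 | 3-[14-(2-iodo-3,5-dimethoxyphenyl)tetradecyl]-5-methoxyphenyl acetate | COc1cc(OC(C)=O)cc(CCCCCCCCCCCCCCc2cc(OC)cc(OC)c2I)c1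
F9 | step 3 | 3-[14-(2-iodo-3,5-dimethoxyphenyl)tetradecyl]-5-methoxyphenol | COc1cc(O)cc(CCCCCCCCCCCCCCc2cc(OC)cc(OC)c2I)c1
F10 | step 3 | robustol tri-O-methyl ether | COc1cc2cc(c1)Oc1c(OC)cc(OC)cc1CCCCCCCCCCCCCC2
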